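Retrosynthesis (germacrane numbering): remove the O14 isovalerate and the O9 acetate; shift the lactone acyl bond C12–O6 to O9, which turns the trans-fused five-membered lactone into a bridged six-membered lactone; cut C6–C7 (carbonyl allylation), then C7=C11 and C12–O9 (metathesis, esterification), C9–C10 (alkenyl addition to an aldehyde) and C1=C10 (Wittig), back to nerol, (S)-but-3-ene-1,2-diol and 2-(bromomethyl)acrylic acid.
Forward: the C1–C6/C10/C14 alkenyl iodide (steps 1–6) and the C7–C9 aldehyde (steps 7–9) are joined at C9–C10 (step 10); O9 is acylated and the temporary six-membered lactone closed by metathesis (steps 11–12); the C6 enal is unveiled (steps 13–14); the ten-membered ring is closed at C6–C7 (step 15); acyl transfer from O9 to O6 builds the five-membered lactone (step 16); acetylation, desilylation and isovalerylation finish the route (steps 17–19).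
Enabling feature: in the target O9 and C11 sit on the same face of the ten-membered ring and are 1,3-related through C8, so C12 can be parked on O9 as an unsaturated six-membered lactone (O9, C9, C8, C7, C11, C12) that is absent from the target; this ring locks the geometry of the C7=C11 allyl unit, lets the chain leaving C9 reach C7 on one face only, and is opened again when O6 takes over C12.
Stereochemistry: C8 from the chiral pool; C9 by Felkin–Anh addition (step 10); C7 and C6 in step 15 (1,3-cis bridge and closed chair of the ring-locked allylchromium); Z-C4=C5 from nerol, Z-C1=C10 from the iodo-Wittig reaction and a stereoretentive coupling.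

Key step: step 15

Remark: atom numbers are those of the germacrane skeleton (C6 lactone carbinol, C7 ring-fusion carbon, C11=C13 exocyclic methylene, C12 carbonyl, C14 oxymethyl on C10, C15 methyl on C4); the target is taken as the 6α,12-olide with 7α-H, 8β-OH and 9β-OAc, which is what the given configuration (6R,7R,8S,9R) corresponds to.

Step 1
Reactants: 1 nerol
Product: 2 neryl 4-methoxybenzyl ether
Conditions: NaH, 4-methoxybenzyl chloride, THF/DMF, 0 → 23 °C
Reagents that add atoms: 4-methoxybenzyl chloride, COc1ccc(CCl)cc1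
Why: Williamson etherification of the primary allylic alkoxide; the Z-trisubstituted alkene that becomes C4=C5 is not touched.

Step 2
Reactants: 2 neryl 4-methoxybenzyl ether
Product: 3 6,7-epoxide of 2
Conditions: mCPBA (1.0 equiv), CH2Cl2, −20 → 0 °C
Reagents that add atoms: 3-chloroperoxybenzoic acid, OOC(=O)c1cccc(Cl)c1
Why: Prilezhaev epoxidation should take the remote, more electron-rich alkene because the other one is deactivated by the allylic ether oxygen; the new oxirane centre is destroyed in step 3, so its configuration does not matter.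

Step 3
Reactants: 3 6,7-epoxide
Product: 5 (4Z)-6-[(4-methoxybenzyl)oxy]-4-methylhex-4-enal, via glycol 4 (not isolated)
Conditions: H5IO6, THF/H2O, 0 °C
Reagents that add atoms: none
Why: acid-mediated epoxide hydrolysis followed by periodate glycol cleavage (Malaprade reaction) in one flask releases C1 as the aldehyde and the isopropylidene carbon as acetone, leaving the Z alkene and the PMB ether intact.

Step 4
Reactants: 5 (4Z)-6-[(4-methoxybenzyl)oxy]-4-methylhex-4-enal; 6 ethyl (triphenyl-λ5-phosphanylidene)acetate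
Product: 8 ethyl (2Z,6Z)-2-iodo-8-[(4-methoxybenzyl)oxy]-6-methylocta-2,6-dienoate, via iodo ylide 7 (not isolated)
Conditions: 6, N-iodosuccinimide, CH2Cl2, −20 °C; then 5, 0 → 23 °C
Reagents that add atoms: N-iodosuccinimide, O=C1CCC(=O)N1I
Why: iodination of the stabilised ylide (the succinimide anion takes the proton) followed by Wittig olefination; as with other ester-stabilised ylides the alkyl chain should end up trans to the ester and cis to iodine, which fixes C14 trans and the future C9 cis to C2 on C1=C10.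

Step 5
Reactants: 8 ethyl (2Z,6Z)-2-iodo-8-[(4-methoxybenzyl)oxy]-6-methylocta-2,6-dienoate
Product: 9 (2Z,6Z)-2-iodo-8-[(4-methoxybenzyl)oxy]-6-methylocta-2,6-dien-1-ol
Conditions: i-Bu2AlH (2.5 equiv), CH2Cl2, −78 °C
Reagents that add atoms: none
Why: 1,2-reduction of the enoate by the aluminium hydride; the alkenyl iodide, both alkene geometries and the PMB ether are inert at −78 °C.

Step 6
Reactants: 9 (2Z,6Z)-2-iodo-8-[(4-methoxybenzyl)oxy]-6-methylocta-2,6-dien-1-ol
Product: 10 tert-butyl({(2Z,6Z)-2-iodo-8-[(4-methoxybenzyl)oxy]-6-methylocta-2,6-dien-1-yl}oxy)dimethylsilane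
Conditions: TBSCl, imidazole, DMF, 0 → 23 °C
Reagents that add atoms: tert-butyldimethylsilyl chloride, CC(C)(C)[Si](C)(C)Cl
Why: silylation of the primary allylic alcohol; a silyl ether (not an ester) is placed on O14 so that the later alkenylchromium carries no β-leaving group.

Step 7
Reactants: 11 (2S)-but-3-ene-1,2-diol
Product: 12 (3S)-3,4-bis[(tert-butyldimethylsilyl)oxy]but-1-ene
Conditions: TBSCl (2.4 equiv), imidazole, DMF, 23 °C
Reagents that add atoms: tert-butyldimethylsilyl chloride, CC(C)(C)[Si](C)(C)Cl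
Why: exhaustive silylation; the stereocentre (future C8) is not involved.

Step 8
Reactants: 12 (3S)-3,4-bis[(tert-butyldimethylsilyl)oxy]but-1-ene
Product: 13 (2S)-2-[(tert-butyldimethylsilyl)oxy]but-3-en-1-ol
Conditions: HF·pyridine, pyridine, THF, 0 °C
Reagents that add atoms: none
Why: selective fluoride-mediated cleavage of the sterically more accessible primary silyl ether in the presence of the secondary one.

Step 9
Reactants: 13 (2S)-2-[(tert-butyldimethylsilyl)oxy]but-3-en-1-ol
Product: 14 (2S)-2-[(tert-butyldimethylsilyl)oxy]but-3-enal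
Conditions: Dess–Martin periodinane, CH2Cl2, 0 → 23 °C; used crude at once
Reagents that add atoms: none
Why: Dess–Martin oxidation under non-basic conditions should keep the α-stereocentre and the β,γ-alkene in place; the aldehyde is not stored.

Step 10
Reactants: 10 tert-butyl({(2Z,6Z)-2-iodo-8-[(4-methoxybenzyl)oxy]-6-methylocta-2,6-dien-1-yl}oxy)dimethylsilane; 14 (2S)-2-[(tert-butyldimethylsilyl)oxy]but-3-enal
Product: 16 (3S,4R,5Z,9Z)-3-[(tert-butyldimethylsilyl)oxy]-5-({[tert-butyldimethylsilyl]oxy}methyl)-11-[(4-methoxybenzyl)oxy]-9-methylundeca-1,5,9-trien-4-ol, via alkenylchromium dichloride 15 (not isolated)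
Conditions: CrCl2 (5 equiv), NiCl2 (1 mol%), DMSO, 23 °C; 14 in 1.5-fold excess
Reagents that add atoms: none
Why: Nozaki–Hiyama–Kishi coupling, in which zerovalent nickel inserts into the carbon–iodine bond with retention of alkene geometry and hands the alkenyl group to trivalent chromium; the neutral reagent should not epimerise 14 and should add by the polar Felkin–Anh mode (silyloxy group anti to the incoming alkenyl), giving the 8,9-anti alcohol (9R).

Step 11
Reactants: 16 (3S,4R,5Z,9Z)-3-[(tert-butyldimethylsilyl)oxy]-5-({[tert-butyldimethylsilyl]oxy}methyl)-11-[(4-methoxybenzyl)oxy]-9-methylundeca-1,5,9-trien-4-ol; 17 2-(bromomethyl)prop-2-enoic acid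
Product: 18 (3S,4R,5Z,9Z)-3-[(tert-butyldimethylsilyl)oxy]-5-({[tert-butyldimethylsilyl]oxy}methyl)-11-[(4-methoxybenzyl)oxy]-9-methylundeca-1,5,9-trien-4-yl 2-(bromomethyl)prop-2-enoate
Conditions: N,N′-diisopropylcarbodiimide, DMAP (0.1 equiv), CH2Cl2, −20 → 0 °C
Reagents that add atoms: none
Why: Steglich esterification of the only free hydroxyl (O9) with retention at C9; low temperature and catalytic DMAP limit attack on the allylic bromide.

Step 12
Reactants: 18 (3S,4R,5Z,9Z)-3-[(tert-butyldimethylsilyl)oxy]-5-({[tert-butyldimethylsilyl]oxy}methyl)-11-[(4-methoxybenzyl)oxy]-9-methylundeca-1,5,9-trien-4-yl 2-(bromomethyl)prop-2-enoate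
Product: 19 (5S,6R)-3-(bromomethyl)-5-[(tert-butyldimethylsilyl)oxy]-6-[(1Z,5Z)-1-({[tert-butyldimethylsilyl]oxy}methyl)-7-[(4-methoxybenzyl)oxy]-5-methylhepta-1,5-dien-1-yl]-5,6-dihydro-2H-pyran-2-one
Conditions: RuCl2(H2IMes)(=CH-C6H4-2-OiPr) (second-generation Hoveyda–Grubbs catalyst, 5 mol%), toluene, 80 °C, 5 mM
Reagents that add atoms: none
Why: ring-closing metathesis between the terminal vinyl group and the 1,1-disubstituted acrylate closes the six-membered unsaturated lactone with loss of ethylene, the trisubstituted alkenes being too hindered to compete; the ring holds C8 cis to the carbonyl C12 on the new C7=C11 bond.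

Step 13
Reactants: 19 (5S,6R)-3-(bromomethyl)-5-[(tert-butyldimethylsilyl)oxy]-6-[(1Z,5Z)-1-({[tert-butyldimethylsilyl]oxy}methyl)-7-[(4-methoxybenzyl)oxy]-5-methylhepta-1,5-dien-1-yl]-5,6-dihydro-2H-pyran-2-one
Product: 20 (5S,6R)-3-(bromomethyl)-5-[(tert-butyldimethylsilyl)oxy]-6-[(1Z,5Z)-1-({[tert-butyldimethylsilyl]oxy}methyl)-7-hydroxy-5-methylhepta-1,5-dien-1-yl]-5,6-dihydro-2H-pyran-2-one
Conditions: DDQ, CH2Cl2/pH 7 buffer, 0 °C
Reagents that add atoms: none
Why: oxidative cleavage of the PMB ether by DDQ under buffered conditions, which silyl ethers, the allylic bromide and the lactone should survive.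

Step 14
Reactants: 20 (5S,6R)-3-(bromomethyl)-5-[(tert-butyldimethylsilyl)oxy]-6-[(1Z,5Z)-1-({[tert-butyldimethylsilyl]oxy}methyl)-7-hydroxy-5-methylhepta-1,5-dien-1-yl]-5,6-dihydro-2H-pyran-2-one
Product: 21 (2Z,6Z)-7-[(2R,3S)-5-(bromomethyl)-3-[(tert-butyldimethylsilyl)oxy]-6-oxo-3,6-dihydro-2H-pyran-2-yl]-8-[(tert-butyldimethylsilyl)oxy]-3-methylocta-2,6-dienal
Conditions: MnO2 (excess), CH2Cl2, 23 °C
Reagents that add atoms: none
Why: selective MnO2 oxidation of the primary allylic alcohol to the neral-type Z-enal under neutral conditions, which should preserve the alkene geometry.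

Step 15
Reactants: 21 (2Z,6Z)-7-[(2R,3S)-5-(bromomethyl)-3-[(tert-butyldimethylsilyl)oxy]-6-oxo-3,6-dihydro-2H-pyran-2-yl]-8-[(tert-butyldimethylsilyl)oxy]-3-methylocta-2,6-dienal
Product: 23 (1(10)Z,4Z,6R,7S,8S,9R)-8,14-bis[(tert-butyldimethylsilyl)oxy]-6-hydroxygermacra-1(10),4,11(13)-trien-12,9-olide, via allylchromium dichloride 22 (not isolated)
Conditions: CrCl2 (8 equiv), THF/DMF 4:1, 23 °C, syringe-pump addition of 21 to a final 2 mM; aqueous NH4Cl work-up
Reagents that add atoms: none
Why: CrCl2 reduces the allylic bromide by two single-electron transfers to the allylchromium 22, which adds through its γ-carbon C7 to the tethered C6 aldehyde in a closed six-membered (Zimmerman–Traxler) transition state, i.e. an intramolecular Nozaki–Hiyama–Kishi (Barbier-type) carbonyl allylation, a reaction type with close precedent for closing ten-membered carbocycles from 2-(bromomethyl)alk-2-enoates. The ten-membered ring closes by exo addition to the carbonyl (10-exo-trig at C6) with allylic transposition (SE2′) that makes C11=C13 the exocyclic methylene, and because the tether spans C9 and C7 of the lactone the product is a bridged bicyclo[7.3.1] lactone. C7 is set by the temporary ring: the seven-atom tether leaves C9 on one face of the six-membered lactone and can reach C7 only on that face (1,3-cis bridge), which is the 7α-H configuration. C6 is set by the same ring in a second way: it holds C8 cis to C12, so the reagent is locked as the E-type γ-substituted allylchromium, and the chair with the enal residue pseudo-equatorial (the axial alternative would drive C5 into C10) should give the 6,7-anti relationship, i.e. the 6α-hydroxyl (6R). The step needs γ- over α-attack, which is inherent to allylchromium reagents, ring closure over oligomerisation, which slow addition at high dilution secures, and selective reduction of the carbon–bromine bond, which divalent chromium delivers in the presence of the enal, the lactone and the silyl ethers.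

Step 16
Reactants: 23 (1(10)Z,4Z,6R,7S,8S,9R)-8,14-bis[(tert-butyldimethylsilyl)oxy]-6-hydroxygermacra-1(10),4,11(13)-trien-12,9-olide
Product: 24 (1(10)Z,4Z,6R,7S,8S,9R)-8,14-bis[(tert-butyldimethylsilyl)oxy]-9-hydroxygermacra-1(10),4,11(13)-trien-12,6-olide
Conditions: PPTS (0.2 equiv), CH2Cl2, 23 → 40 °C
Reagents that add atoms: none
Why: acid-catalysed intramolecular transesterification (translactonisation) by 5-exo-trig attack of O6 on C12 and expulsion of O9 should be driven by the exchange of a bridged six-membered lactone for a trans-fused five-membered one; only acyl–oxygen bonds are broken, so no stereocentre changes.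

Step 17
Reactants: 24 (1(10)Z,4Z,6R,7S,8S,9R)-8,14-bis[(tert-butyldimethylsilyl)oxy]-9-hydroxygermacra-1(10),4,11(13)-trien-12,6-olide
Product: 25 (1(10)Z,4Z,6R,7S,8S,9R)-9-acetoxy-8,14-bis[(tert-butyldimethylsilyl)oxy]germacra-1(10),4,11(13)-trien-12,6-olide
Conditions: Ac2O, pyridine, DMAP (cat.), CH2Cl2, 0 → 23 °C
Reagents that add atoms: acetic anhydride, CC(=O)OC(C)=O
Why: DMAP-catalysed acetylation of the only free hydroxyl (O9), the oxygen that carried the temporary lactone.

Step 18
Reactants: 25 (1(10)Z,4Z,6R,7S,8S,9R)-9-acetoxy-8,14-bis[(tert-butyldimethylsilyl)oxy]germacra-1(10),4,11(13)-trien-12,6-olide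
Product: 26 (1(10)Z,4Z,6R,7R,8S,9R)-9-acetoxy-8,14-dihydroxygermacra-1(10),4,11(13)-trien-12,6-olide
Conditions: HF·pyridine, pyridine, THF, 0 → 23 °C
Reagents that add atoms: none
Why: fluoride-mediated cleavage of both silyl ethers under buffered, non-basic conditions, chosen so that the acetyl group should stay on O9 and the α-methylene lactone is not attacked.

Step 19
Reactants: 26 (1(10)Z,4Z,6R,7R,8S,9R)-9-acetoxy-8,14-dihydroxygermacra-1(10),4,11(13)-trien-12,6-olide
Product: 27 target, (1(10)Z,4Z,6R,7R,8S,9R)-9-acetoxy-8-hydroxy-14-[(3-methylbutanoyl)oxy]germacra-1(10),4,11(13)-trien-12,6-olide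
Conditions: 3-methylbutanoyl chloride (1.1 equiv), 2,4,6-collidine, CH2Cl2, −78 → −30 °C
Reagents that add atoms: 3-methylbutanoyl chloride, CC(C)CC(Cl)=O
Why: kinetically selective acylation of the primary allylic 14-hydroxyl over the hindered secondary 8-hydroxyl with a weak, non-nucleophilic base at low temperature.

Compound list
1 | nerol, (2Z)-3,7-dimethylocta-2,6-dien-1-ol | CC(C)=CCC/C(C)=C\CO | starting material
2 | neryl 4-methoxybenzyl ether, 1-({[(2Z)-3,7-dimethylocta-2,6-dien-1-yl]oxy}methyl)-4-methoxybenzene | CC(C)=CCC/C(C)=C\COCc1ccc(OC)cc1 | intermediate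
3 | 3-{(3Z)-5-[(4-methoxybenzyl)oxy]-3-methylpent-3-en-1-yl}-2,2-dimethyloxirane (both oxirane configurations) | CC1(C)OC1CC/C(C)=C\COCc1ccc(OC)cc1 | intermediate
4 | (6Z)-8-[(4-methoxybenzyl)oxy]-2,6-dimethyloct-6-ene-2,3-diol (both C3 configurations; formed in the flask) | CC(C)(O)C(O)CC/C(C)=C\COCc1ccc(OC)cc1 | intermediate
5 | (4Z)-6-[(4-methoxybenzyl)oxy]-4-methylhex-4-enal | O=CCC/C(C)=C\COCc1ccc(OC)cc1 | intermediate
6 | ethyl (triphenyl-λ5-phosphanylidene)acetate | CCOC(=O)C=P(c1ccccc1)(c1ccccc1)c1ccccc1 | starting material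
7 | ethyl iodo(triphenyl-λ5-phosphanylidene)acetate (formed in the flask) | CCOC(=O)C(I)=P(c1ccccc1)(c1ccccc1)c1ccccc1 | intermediate
8 | ethyl (2Z,6Z)-2-iodo-8-[(4-methoxybenzyl)oxy]-6-methylocta-2,6-dienoate | CCOC(=O)/C(I)=C/CC/C(C)=C\COCc1ccc(OC)cc1 | intermediate
9 | (2Z,6Z)-2-iodo-8-[(4-methoxybenzyl)oxy]-6-methylocta-2,6-dien-1-ol | OC/C(I)=C/CC/C(C)=C\COCc1ccc(OC)cc1 | intermediate
10 | tert-butyl({(2Z,6Z)-2-iodo-8-[(4-methoxybenzyl)oxy]-6-methylocta-2,6-dien-1-yl}oxy)dimethylsilane | CC(C)(C)[Si](C)(C)OC/C(I)=C/CC/C(C)=C\COCc1ccc(OC)cc1 | intermediate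
11 | (2S)-but-3-ene-1,2-diol | C=C[C@H](O)CO | starting material
12 | (3S)-3,4-bis[(tert-butyldimethylsilyl)oxy]but-1-ene | C=C[C@H](O[Si](C)(C)C(C)(C)C)CO[Si](C)(C)C(C)(C)C | intermediate
13 | (2S)-2-[(tert-butyldimethylsilyl)oxy]but-3-en-1-ol | C=C[C@H](O[Si](C)(C)C(C)(C)C)CO | intermediate
14 | (2S)-2-[(tert-butyldimethylsilyl)oxy]but-3-enal | C=C[C@H](O[Si](C)(C)C(C)(C)C)C=O | intermediate
15 | alkenylchromium dichloride derived from 10 (formed in the flask) | CC(C)(C)[Si](C)(C)OC/C([Cr](Cl)Cl)=C/CC/C(C)=C\COCc1ccc(OC)cc1 | intermediate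
16 | (3S,4R,5Z,9Z)-3-[(tert-butyldimethylsilyl)oxy]-5-({[tert-butyldimethylsilyl]oxy}methyl)-11-[(4-methoxybenzyl)oxy]-9-methylundeca-1,5,9-trien-4-ol | COc1ccc(COC/C=C(/C)CC/C=C(/CO[Si](C)(C)C(C)(C)C)[C@@H](O)[C@@H](O[Si](C)(C)C(C)(C)C)C=C)cc1 | intermediate
17 | 2-(bromomethyl)prop-2-enoic acid | C=C(CBr)C(=O)O | starting material
18 | (3S,4R,5Z,9Z)-3-[(tert-butyldimethylsilyl)oxy]-5-({[tert-butyldimethylsilyl]oxy}methyl)-11-[(4-methoxybenzyl)oxy]-9-methylundeca-1,5,9-trien-4-yl 2-(bromomethyl)prop-2-enoate | COc1ccc(COC/C=C(/C)CC/C=C(/CO[Si](C)(C)C(C)(C)C)[C@@H](OC(=O)C(=C)CBr)[C@@H](O[Si](C)(C)C(C)(C)C)C=C)cc1 | intermediate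
19 | (5S,6R)-3-(bromomethyl)-5-[(tert-butyldimethylsilyl)oxy]-6-[(1Z,5Z)-1-({[tert-butyldimethylsilyl]oxy}methyl)-7-[(4-methoxybenzyl)oxy]-5-methylhepta-1,5-dien-1-yl]-5,6-dihydro-2H-pyran-2-one | COc1ccc(COC/C=C(/C)CC/C=C(/CO[Si](C)(C)C(C)(C)C)[C@H]2OC(=O)C(CBr)=C[C@@H]2O[Si](C)(C)C(C)(C)C)cc1 | intermediate
20 | (5S,6R)-3-(bromomethyl)-5-[(tert-butyldimethylsilyl)oxy]-6-[(1Z,5Z)-1-({[tert-butyldimethylsilyl]oxy}methyl)-7-hydroxy-5-methylhepta-1,5-dien-1-yl]-5,6-dihydro-2H-pyran-2-one | OC/C=C(/C)CC/C=C(/CO[Si](C)(C)C(C)(C)C)[C@H]1OC(=O)C(CBr)=C[C@@H]1O[Si](C)(C)C(C)(C)C | intermediate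
21 | (2Z,6Z)-7-[(2R,3S)-5-(bromomethyl)-3-[(tert-butyldimethylsilyl)oxy]-6-oxo-3,6-dihydro-2H-pyran-2-yl]-8-[(tert-butyldimethylsilyl)oxy]-3-methylocta-2,6-dienal | O=C/C=C(/C)CC/C=C(/CO[Si](C)(C)C(C)(C)C)[C@H]1OC(=O)C(CBr)=C[C@@H]1O[Si](C)(C)C(C)(C)C | intermediate
22 | allylchromium dichloride derived from 21 (formed in the flask) | O=C/C=C(/C)CC/C=C(/CO[Si](C)(C)C(C)(C)C)[C@H]1OC(=O)C(C[Cr](Cl)Cl)=C[C@@H]1O[Si](C)(C)C(C)(C)C | intermediate
23 | (1(10)Z,4Z,6R,7S,8S,9R)-8,14-bis[(tert-butyldimethylsilyl)oxy]-6-hydroxygermacra-1(10),4,11(13)-trien-12,9-olide (bridged six-membered lactone, 6α-OH, 8β-OSi, 9β-O) | C=C1C(=O)O[C@H]2[C@@H](O[Si](C)(C)C(C)(C)C)[C@@H]1[C@H](O)/C=C(/C)CC/C=C2/CO[Si](C)(C)C(C)(C)C | intermediate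
24 | (1(10)Z,4Z,6R,7S,8S,9R)-8,14-bis[(tert-butyldimethylsilyl)oxy]-9-hydroxygermacra-1(10),4,11(13)-trien-12,6-olide | C=C1C(=O)O[C@@H]2/C=C(/C)CC/C=C(/CO[Si](C)(C)C(C)(C)C)[C@@H](O)[C@@H](O[Si](C)(C)C(C)(C)C)[C@@H]12 | intermediate
25 | (1(10)Z,4Z,6R,7S,8S,9R)-9-acetoxy-8,14-bis[(tert-butyldimethylsilyl)oxy]germacra-1(10),4,11(13)-trien-12,6-olide | C=C1C(=O)O[C@@H]2/C=C(/C)CC/C=C(/CO[Si](C)(C)C(C)(C)C)[C@@H](OC(C)=O)[C@@H](O[Si](C)(C)C(C)(C)C)[C@@H]12 | intermediate
26 | (1(10)Z,4Z,6R,7R,8S,9R)-9-acetoxy-8,14-dihydroxygermacra-1(10),4,11(13)-trien-12,6-olide | C=C1C(=O)O[C@@H]2/C=C(/C)CC/C=C(/CO)[C@@H](OC(C)=O)[C@@H](O)[C@@H]12 | intermediate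
27 | (1(10)Z,4Z,6R,7R,8S,9R)-9-acetoxy-8-hydroxy-14-[(3-methylbutanoyl)oxy]germacra-1(10),4,11(13)-trien-12,6-olide (CNP0603244.1) | C=C1C(=O)O[C@@H]2/C=C(/C)CC/C=C(/COC(=O)CC(C)C)[C@@H](OC(C)=O)[C@@H](O)[C@@H]12 | target

Total step count: 19. Longest linear sequence: 16 steps (steps 1–6, then 10–19); steps 7–9 make the second fragment.

Steps most likely to fail

1. Step 15 (ring closure). The bridged transition state may be too strained for the lactone to hold the C9 side chain over the ring, so that intermolecular allylation to oligomers or plain reduction of the carbon–bromine bond takes over; an open transition state would also erode the anti preference at C6.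

2. Step 10 (fragment coupling). Facial selectivity at C9 may be insufficient, and the α-silyloxy β,γ-unsaturated aldehyde may degrade (epimerisation at C8, migration of the alkene into conjugation) before it is trapped. The fallback sets out from 16 as obtained together with its C9 epimer F1 and returns to 16. Dess–Martin oxidation of the mixture gives the single enone F2. A reagent-controlled Corey–Bakshi–Shibata reduction ((R)-2-methyl-oxazaborolidine, BH3·SMe2, THF, −30 °C), with the trisubstituted alkenyl arm as the large group, should then deliver hydride to the face that gives the 9R alcohol.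

3. Step 16 (lactone shift). The acyl transfer may stall if the ten-membered ring does not bring O6 over C12, or the acid may ionise the allylic C6–O bond. The fallback sets out from 23 and returns at 24. LiOH in THF/H2O at 0 °C opens the lactone to the dihydroxy acid F3 (no other ester is present at this stage). Acidification with dilute aqueous HCl to pH 3 should then let the acid close kinetically to the five-membered lactone on O6.

Further compounds
F1 | step 10 | (3S,4S,5Z,9Z)-3-[(tert-butyldimethylsilyl)oxy]-5-({[tert-butyldimethylsilyl]oxy}methyl)-11-[(4-methoxybenzyl)oxy]-9-methylundeca-1,5,9-trien-4-ol | COc1ccc(COC/C=C(/C)CC/C=C(/CO[Si](C)(C)C(C)(C)C)[C@H](O)[C@@H](O[Si](C)(C)C(C)(C)C)C=C)cc1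
F2 | step 10 | (3S,5Z,9Z)-3-[(tert-butyldimethylsilyl)oxy]-5-({[tert-butyldimethylsilyl]oxy}methyl)-11-[(4-methoxybenzyl)oxy]-9-methylundeca-1,5,9-trien-4-one | COc1ccc(COC/C=C(/C)CC/C=C(/CO[Si](C)(C)C(C)(C)C)C(=O)[C@@H](O[Si](C)(C)C(C)(C)C)C=C)cc1
F3 | step 16 | (1(10)Z,4Z,6R,7S,8S,9R)-8,14-bis[(tert-butyldimethylsilyl)oxy]-6,9-dihydroxygermacra-1(10),4,11(13)-trien-12-oic acid | C=C(C(=O)O)[C@H]1[C@H](O)/C=C(/C)CC/C=C(/CO[Si](C)(C)C(C)(C)C)[C@@H](O)[C@H]1O[Si](C)(C)C(C)(C)C
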